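Early times show the pattern: after 1.00 min the south-east run holds 0.0780 M of links and the east run 0.0960 M, so the ratio of the links, east to south-east, reads 1.23, smaller than the ratio of the charges, 5.33.

| flask | first end groups | gas | remark | time |
|---|---|---|---|---|
| south-east | 0.30 M | 200 mM (held) | run made earlier |  |
| east | 1.6 M | 200 mM (held) | run made earlier |  |
| summer | 0.25 M | 200 mM (held) |  | 5.0 min |
| midnight | 0.50 M | 200 mM (held) |  | 5.0 min |
| dawn | 1.0 M | 200 mM (held) |  | 5.0 min |

- south-east (time / min: links / %): 0.417: 9; 0.667: 15; 1.00: 26; 2.00: 49; 3.00: 69; 5.00: 84
- east (time / min: links / %): 0.333: 2; 1.00: 6; 2.00: 5; 2.50: 7; 4.00: 9; 5.00: 10

(standard deviation of a reading: 1.5 percentage points)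

- percentages count the first end groups that a species holds: one side product counts as two
- at the start none of second end groups is dissolved
- steps that have been proposed: first end groups + second end groups <-> links + released group; first end groups + links -> side product; gas <-> second end groups
- "hardly changes" means that all values lie within two and a half points (for a concentration: within two and a half percent of the largest)

- [links] at the end for summer, midnight, dawn, in this order
- how that number moves from the first to the last of them (falls all the way / rises all the way / rises, then falls / falls, then rises / hardly changes)

Start with the main step, and as a working assumption treat first end groups + second end groups as instant: what dissolves reacts on arrival, and you take gas uptake as the rate-limiting step. The south-east reading at 2.00 min then gives a supply of 0.0735 M min⁻¹. Your budget is that supply times the time asked, the second end groups you reckon to arrive by the end at that supply: 0.367 M. It is a reading, with the scatter of one, and you carry it over to summer, midnight and dawn, whose gas is held at 200 mM as in the south-east run.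

Now add the charge, since each link takes one first end group. Summer, with 0.25 M, is charged below the budget, so in this reckoning first end groups are its limiting reagent, and its charge divided by the supply gives 3.40 min. Midnight and dawn are charged above it, so in this reckoning the budget stands in place of their charge.

Then add first end groups + links → side product, which grows with both concentrations. The east run ends at 0.160 M of links, which is 0.207 M under the budget. You therefore expect summer just under its charge, midnight under the budget, and dawn lower again, so the row should rise, then fall.

The forecast gives 0.21 M, 0.31 M and 0.28 M, shape rises, then falls, holding that “gas dissolution limits supply”. It puts the supply at about 0.08 M/min, where yours is 0.0735 M min⁻¹.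

The flask gives 0.219 M, 0.307 M and 0.237 M: rises, then falls.

    first end groups + second end groups ⇌ links + released group (K = 86.0, k = 4.36 M⁻¹ s⁻¹)
    first end groups + links → side product (k = 0.00584 M⁻¹ s⁻¹)
    gas ⇌ second end groups, rate k3*(csat - [second end groups]) (kL = 0.00662 s⁻¹)

After 5.00 min, dawn holds 30.9% of its charge in side product and 23.7% in links. Put the budget of 0.367 M beside the released group, which counts the net turnover of the main step. At that time midnight has released 0.367 M and dawn 0.392 M, while summer, charged below the budget, stands at 0.232 M.

The data are simulated with constants of no real substance; scatter was added.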